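Slowness is worth something only against a clock: you want intermediate, it couples on to target at a modest pace, and you must choose the next run.

    substrate → intermediate (k1 = 0.043 /s)
    partner + intermediate ⇌ target (K2 = 190 /M, k2 = 1.9 /M/s)
    2 intermediate → homo product (k3 = 0.16 /M/s)
    substrate → decomposition product (k4 = 8.6 × 10⁻⁶ /s)

| flask | substrate | partner | time | remark |
|---|---|---|---|---|
| eta | 2.0 mM | 1.50 equiv | 80 s | everything together in a closed stirred flask, run for 80 s |
| zeta | 2.0 mM | 1.50 equiv |  | one stirred flow tank at steady state, fed with the mixture as stated, mean residence time 80 s |
| beta | 2.0 mM (fed, over 80.0 s) | 1.50 equiv | 80 s | all but substrate at the start; substrate goes in evenly over 80.0 s, the run ends at 80 s |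
| theta | 2.0 mM | 1.50 equiv |  | a single well-mixed tank run continuously and read at steady state, 400 s in it on average |

- the set-up with the highest amount of intermediate at the outlet or at the end, in percent of the substrate put in ("none" if the first two lie within 2 percentage points) (eta / zeta / beta / theta / none)
- amount of intermediate at the outlet or at the end, in percent of the substrate put in, eta
- amount of intermediate at the outlet or at the end, in percent of the substrate put in, zeta
- amount of intermediate at the outlet or at the end, in percent of the substrate put in, beta
- amount of intermediate at the outlet or at the end, in percent of the substrate put in, theta

- percentages count the substrate that a species holds: one homo product counts as two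
- a step written with two of one species runs at k times the square of its concentration and takes two of it each time
- the stated concentrations are those of everything mixed, before any reaction; amounts are the same in each set-up
- the feed brings no volume worth counting
- run time (eta): 80 s

Follow one molecule of intermediate. With c partner held at its charge (pseudo-first-order), each second it has a chance 0.00570 /s of becoming target, and as target a chance 0.0100 /s of coming back. The two chances add, and their inverse is the relaxation time of the coupling, 63.7 s, the time on which the split between intermediate and target closes on equilibrium.

Substrate's half-life, 16 s, is shorter than that, so making runs ahead of draining. The first half-life of homo coupling at full charge, 1560 s, is far longer than the 80 s of eta, zeta and beta, so I drop that step for those three. Theta's 400 s stands just 3.90 times below that half-life, so there the drop is rough, and I take my theta figure below to be on the high side. The rate of target is then the forward chance times the pool of intermediate and target, less target over the relaxation time.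

eta: substrate left 3.21%, target 20.7%, intermediate 76.1%.

zeta: substrate left 22.5%; target over intermediate is the forward chance over the back chance plus washout; intermediate 61.8%.

theta: substrate left 5.49%, same split, intermediate 64.9%.

beta: substrate left 28.1%; target, with the way back dropped, 13.3%; intermediate 58.6%.

The equilibrium share of intermediate in the pool is 63.7%, and the closed run lasts 1.26 relaxation times. My next run is eta, stopped on time.

The forecast also names eta, saying “so the intermediate stays highest there”, with 75.8%, 61.4%, 62.1% and 61.3% in the order of the questions. It stands lower than mine on theta and higher on beta.

The flask gives 75.6% for eta, 61.4% for zeta, 62.1% for beta and 61.3% for theta, so eta leads. In eta the midpoint of the making of intermediate came at 15.4 s, earlier than the midpoint of the making of target at 41.0 s. Take the same closed flask with 6.00 equiv of partner: the relaxation time falls to 30.5 s, and the same reckoning gives target 55.4%. That flask held target 53.0% and intermediate 42.7%.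

Its constants are made up.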